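**Assumption:** the SMILES is read as (2R,3R), 2,3-cis, i.e. the 3-O-(3-hydroxy-4,5-dimethoxybenzoyl) ester of (−)-epicatechin; the acid, the chloroketone and the aldehyde used below are taken as catalogue chemicals.

## Retrosynthetic overview

- Target ⇒ 3-O-acyl cyanidin (flavylium) chloride: ring C is saturated last by an enantioselective cis delivery of two hydrides, as anthocyanidin reductase does; both stereocentres come from this one step.
- Flavylium ⇒ 2,4,6-trihydroxybenzaldehyde + α-aroyloxy ketone: ring C, the only ring made, closes by O1–C2 attack of the ring A phenol within a chalcone, then loses water to the anthocyanidin.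
- The chalcone carries its carbonyl at the future C2 rather than C4, so no C4 oxygen ever has to be removed; the galloyl-type ester is installed before ring formation, not after.
- α-Aroyloxy ketone ⇒ 2-chloro-3',4'-dihydroxyacetophenone + 3-hydroxy-4,5-dimethoxybenzoic acid (carboxylate alkylation). No protecting groups.

## Route

**Step 1**
Reactants: 1 3-hydroxy-4,5-dimethoxybenzoic acid; 2 2-chloro-1-(3,4-dihydroxyphenyl)ethanone
Product: 3 2-(3,4-dihydroxyphenyl)-2-oxoethyl 3-hydroxy-4,5-dimethoxybenzoate
Conditions: KHCO3 (1.05 equiv), NaI (0.1 equiv), DMF, N2, rt → 40 °C, 6 h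
Reagents that add atoms: none
Why: SN2 O-alkylation of a carboxylate by a phenacyl chloride (Finkelstein-assisted phenacyl ester formation); hydrogencarbonate deprotonates only the carboxylic acid (pKa about 4), not the phenols (pKa 8–10), so the ester forms selectively.

**Step 2**
Reactants: 3 2-(3,4-dihydroxyphenyl)-2-oxoethyl 3-hydroxy-4,5-dimethoxybenzoate; 4 2,4,6-trihydroxybenzaldehyde
Product: 7 2-(3,4-dihydroxyphenyl)-5,7-dihydroxy-3-[(3-hydroxy-4,5-dimethoxybenzoyl)oxy]chromenylium chloride, via 2-hydroxychalcone 5 (not isolated), via hemiketal 6 (not isolated)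
Conditions: HCl (g, saturated), EtOAc/AcOH (4:1), 0 °C → rt, 48 h; filter the red salt, wash with Et2O
Reagents that add atoms: hydrogen chloride, SMILES Cl
Why: Robinson anthocyanidin synthesis: acid-catalysed crossed aldol condensation gives chalcone 5, whose E/Z forms equilibrate in HCl so that the ring A phenol closes onto the aryl ketone (O1–C2 bond) and hemiketal 6 aromatises by loss of water; the symmetric aldehyde leaves no regiochemical choice, and the anhydrous, alcohol-free medium spares the ester.

**Step 3**
Reactants: 7 2-(3,4-dihydroxyphenyl)-5,7-dihydroxy-3-[(3-hydroxy-4,5-dimethoxybenzoyl)oxy]chromenylium chloride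
Product: 9 (2R,3R)-2-(3,4-dihydroxyphenyl)-5,7-dihydroxychroman-3-yl 3-hydroxy-4,5-dimethoxybenzoate (target), via 4H-chromene 8 (not isolated)
Conditions: H2 (50 bar), [Ir(cod)Cl]2 (2.5 mol %), (R)-SegPhos (5.5 mol %), THF/(CF3)2CHOH (3:1), 30 °C, 24 h
Reagents that add atoms: none
Why: Proposed new method: the flavylium is the oxygen analogue of a 2-aryl-3-substituted quinolinium or pyridinium salt, which iridium–bisphosphine hydrides reduce enantio- and cis-selectively (the closest known reaction type, together with iridium-catalysed hydrogenation of cyclic oxocarbenium chlorides and the long-known racemic Pt hydrogenation of cyanidin chloride to epicatechin); outer-sphere hydride transfer to C4 gives enol ether 8, the HCl released protonates C3 to the C2 oxocarbenium whose C3 centre equilibrates through 8 (dynamic kinetic resolution), and the chiral Ir–H delivers the second hydride to C2 anti to the participating 3-acyloxy group, so C2 and C3 are set together as cis; the (2R,3R) sense is fixed by the ligand hand, (R) being assigned by analogy and replaced by (S)-SegPhos in the same step if chiral HPLC shows the mirror image.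

## Compound list

1 | 3-hydroxy-4,5-dimethoxybenzoic acid (3,4-di-O-methylgallic acid) | COc1cc(C(=O)O)cc(O)c1OC | starting material
2 | 2-chloro-1-(3,4-dihydroxyphenyl)ethanone | O=C(CCl)c1ccc(O)c(O)c1 | starting material
3 | 2-(3,4-dihydroxyphenyl)-2-oxoethyl 3-hydroxy-4,5-dimethoxybenzoate | COc1cc(C(=O)OCC(=O)c2ccc(O)c(O)c2)cc(O)c1OC | intermediate
4 | 2,4,6-trihydroxybenzaldehyde | O=Cc1c(O)cc(O)cc1O | starting material
5 | (E)-3-(3,4-dihydroxyphenyl)-3-oxo-1-(2,4,6-trihydroxyphenyl)prop-1-en-2-yl 3-hydroxy-4,5-dimethoxybenzoate (2-hydroxychalcone, the isomer that cyclises) | COc1cc(C(=O)O/C(=C/c2c(O)cc(O)cc2O)C(=O)c2ccc(O)c(O)c2)cc(O)c1OC | intermediate (not isolated)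
6 | 2-(3,4-dihydroxyphenyl)-2,5,7-trihydroxy-2H-chromen-3-yl 3-hydroxy-4,5-dimethoxybenzoate (hemiketal, racemic at C2, centre lost on dehydration) | COc1cc(C(=O)OC2=Cc3c(O)cc(O)cc3OC2(O)c2ccc(O)c(O)c2)cc(O)c1OC | intermediate (not isolated)
7 | 2-(3,4-dihydroxyphenyl)-5,7-dihydroxy-3-[(3-hydroxy-4,5-dimethoxybenzoyl)oxy]chromenylium chloride | COc1cc(C(=O)Oc2cc3c(O)cc(O)cc3[o+]c2-c2ccc(O)c(O)c2)cc(O)c1OC.[Cl-] | intermediate
8 | 2-(3,4-dihydroxyphenyl)-5,7-dihydroxy-4H-chromen-3-yl 3-hydroxy-4,5-dimethoxybenzoate | COc1cc(C(=O)OC2=C(c3ccc(O)c(O)c3)Oc3cc(O)cc(O)c3C2)cc(O)c1OC | intermediate (not isolated)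
9 | (2R,3R)-2-(3,4-dihydroxyphenyl)-5,7-dihydroxychroman-3-yl 3-hydroxy-4,5-dimethoxybenzoate | COc1cc(C(=O)O[C@@H]2Cc3c(O)cc(O)cc3O[C@@H]2c2ccc(O)c(O)c2)cc(O)c1OC | target

## Summary

Total step count: 3. Longest linear sequence: 3 (steps 1 → 2 → 3).

## Steps most likely to fail

**Step 3 (highest risk).** The enantioselective reduction of an unprotected polyphenolic flavylium has no direct precedent. The catechol or chloride may slow the iridium catalyst, the salt may slip into its neutral quinoidal base, and the cis/trans ratio and ee are untested. The fallback sets out from 7 and returns at 9. Compound 7 is hydrogenated over PtO2 (H2 3 bar, AcOH/EtOAc, rt), the old racemic cyanidin-to-epicatechin reduction, in which syn delivery from the metal surface gives only the 2,3-cis ester. The product is a 1:1 mixture of 9 and its mirror image (2S,3S)-2-(3,4-dihydroxyphenyl)-5,7-dihydroxychroman-3-yl 3-hydroxy-4,5-dimethoxybenzoate F1. Compound 9 is taken out by preparative chiral chromatography (immobilised amylose tris(3,5-dimethylphenylcarbamate), CO2/MeOH with 0.1% HCO2H). This trades catalyst control for a separation and caps the yield at 50%.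

**Step 2.** The free trihydroxybenzaldehyde can self-condense under HCl, and the 3-O-ester on a cationic ring is an activated ester. The fallback sets out from 3 and returns at 8, bypassing 4 and 7. Ketone 3 is α-methylenated (paraformaldehyde, i-Pr2NH·CF3CO2H, cat. CF3CO2H, THF, reflux; Mannich–elimination) to the enone 3-(3,4-dihydroxyphenyl)-3-oxoprop-1-en-2-yl 3-hydroxy-4,5-dimethoxybenzoate F2. This is treated with phloroglucinol F3 (3 equiv) and CF3CO2H in dioxane at rt. Friedel–Crafts conjugate addition gives the adduct 1-(3,4-dihydroxyphenyl)-1-oxo-3-(2,4,6-trihydroxyphenyl)propan-2-yl 3-hydroxy-4,5-dimethoxybenzoate F4, which cyclodehydrates in the same flask to the 4H-chromene 8. Compound 8 is isolated and hydrogenated under the step 3 conditions with 1 equiv of anhydrous HCl (in dioxane) added in place of the acid that 7 would have released.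

**Step 1.** The 4'-phenol of 2 is fairly acidic and could be alkylated by a second molecule of 2, and the catechol is air-sensitive under base. The fallback sets out from 2 and returns at 3. Compound 2 is acetylated under acid (Ac2O, cat. H2SO4, rt) to 4-(2-chloroacetyl)-1,2-phenylene diacetate F5. This is alkylated with the potassium salt of 1 (KHCO3, NaI cat., DMF, rt) to 2-(3,4-diacetoxyphenyl)-2-oxoethyl 3-hydroxy-4,5-dimethoxybenzoate F6. The two aryl acetates are then removed by acid-catalysed methanolysis (cat. HCl, MeOH, 0 °C → rt), which is much faster for aryl acetates than for the alkyl aroate, giving 3.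

## Further compounds

F1 | step 3 | (2S,3S)-2-(3,4-dihydroxyphenyl)-5,7-dihydroxychroman-3-yl 3-hydroxy-4,5-dimethoxybenzoate (enantiomer of 9) | COc1cc(C(=O)O[C@H]2Cc3c(O)cc(O)cc3O[C@H]2c2ccc(O)c(O)c2)cc(O)c1OC
F2 | step 2 | 3-(3,4-dihydroxyphenyl)-3-oxoprop-1-en-2-yl 3-hydroxy-4,5-dimethoxybenzoate | COc1cc(C(=O)OC(=C)C(=O)c2ccc(O)c(O)c2)cc(O)c1OC
F3 | step 2 | phloroglucinol (benzene-1,3,5-triol, purchased) | Oc1cc(O)cc(O)c1
F4 | step 2 | 1-(3,4-dihydroxyphenyl)-1-oxo-3-(2,4,6-trihydroxyphenyl)propan-2-yl 3-hydroxy-4,5-dimethoxybenzoate (racemic, not isolated) | COc1cc(C(=O)OC(Cc2c(O)cc(O)cc2O)C(=O)c2ccc(O)c(O)c2)cc(O)c1OC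
F5 | step 1 | 4-(2-chloroacetyl)-1,2-phenylene diacetate | CC(=O)Oc1ccc(C(=O)CCl)cc1OC(C)=O
F6 | step 1 | 2-(3,4-diacetoxyphenyl)-2-oxoethyl 3-hydroxy-4,5-dimethoxybenzoate | COc1cc(C(=O)OCC(=O)c2ccc(OC(C)=O)c(OC(C)=O)c2)cc(O)c1OC
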